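Ring B is a benzene ring with OH at C1, the 4-hydroxybenzyl group at C2, OMe at C3, the 2-(3-methoxyphenyl)ethyl chain at C5 and hydrogen at C4 and C6. A carbon substituent flanked by OH and OMe, with one alkyl group para to it, is the pattern made by a 3-monosubstituted cyclobutenone (supplies C1, C4, C5, C6) and a methyl ynol ether MeO–C≡C–CH2Ar (supplies C2, C3).
Retrosynthesis: the ring C phenol is masked as its benzyl ether. Ring B is then cut at C1–C2, C3–C4 and C1–C6, which gives 3-[2-(3-methoxyphenyl)ethyl]cyclobutenone and 1-methoxy-3-[4-(benzyloxy)phenyl]propyne.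
The cyclobutenone is cut across its ring to dichloroketene and 4-(3-methoxyphenyl)but-1-yne, and that alkyne is cut at the ArCH2–CH2 bond to 3-methoxybenzyl bromide and 1-(trimethylsilyl)propyne. The ynol ether is cut at the ArCH2–C(sp) bond to 4-(benzyloxy)benzyl bromide and methoxyacetylene, which comes from chloroacetaldehyde dimethyl acetal.
Forward: rings A and C are bought. The chain is grown on ring A, the four-membered ring is closed on its alkyne end, and the ynol ether is made in a parallel two-step branch. Ring B arises last by union of the two halves, and hydrogenolysis frees the ring C phenol.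
The target has no stereocentre and no stereogenic double bond, so the only thing to control is the orientation in which ketene and alkyne combine.

Key step: step 7

Remark on the chemistry: the ring C phenol is carried as a benzyl ether because 4-(benzyloxy)benzyl bromide is taken to be a catalogue compound. This ether also withstands organolithium bases, prolonged heating and, if needed, methanolic hydroxide.

Step 1
Reactants: 1 1-(trimethylsilyl)propyne; 2 3-methoxybenzyl bromide
Product: 4 [4-(3-methoxyphenyl)but-1-yn-1-yl]trimethylsilane, via lithiated 1-(trimethylsilyl)propyne 3 (not isolated)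
Conditions: 1, n-BuLi, THF, −78 °C; then 2, −78 °C to rt
Reagents that add atoms: none
Why: SN2 alkylation of a silyl-capped propargyllithium by a reactive benzylic bromide takes place at the CH2 terminus, because the bulky silyl group shields the other end and so suppresses allene formation.

Step 2
Reactants: 4 [4-(3-methoxyphenyl)but-1-yn-1-yl]trimethylsilane
Product: 5 1-(but-3-yn-1-yl)-3-methoxybenzene
Conditions: K2CO3 (0.2 equiv), MeOH, rt
Reagents that add atoms: none
Why: Base-catalysed methanolysis of the C(sp)–Si bond (protodesilylation) is the standard mild release of a terminal alkyne and touches neither the aryl methyl ether nor the saturated chain.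

Step 3
Reactants: 5 1-(but-3-yn-1-yl)-3-methoxybenzene; 6 trichloroacetyl chloride
Product: 8 4,4-dichloro-3-[2-(3-methoxyphenyl)ethyl]cyclobut-2-en-1-one, via dichloroketene 7 (not isolated)
Conditions: Zn–Cu couple, Et2O–DME, slow addition of 6, rt
Reagents that add atoms: none
Why: Zinc dehalogenation of 6 releases dichloroketene 7, which undergoes the known (2+2) cycloaddition to terminal alkynes with its carbonyl carbon bonding to the terminal CH, so the chain ends up at C3 of the cyclobutenone, while DME ties up ZnCl2 and the anisole ring is left alone.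

Step 4
Reactants: 8 4,4-dichloro-3-[2-(3-methoxyphenyl)ethyl]cyclobut-2-en-1-one
Product: 9 3-[2-(3-methoxyphenyl)ethyl]cyclobut-2-en-1-one
Conditions: Zn dust, AcOH, TMEDA, EtOH, 0 °C to rt
Reagents that add atoms: none
Why: Reductive dechlorination of an α,α-dichloroketone by zinc in the AcOH–TMEDA buffer is the established sequel to the dichloroketene addition and removes both chlorines without reducing or isomerising the strained enone.

Step 5
Reactants: 10 chloroacetaldehyde dimethyl acetal
Product: 12 methoxyacetylene, via sodium methoxyacetylide 11 (not isolated)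
Conditions: NaNH2 (3 equiv), liq. NH3, −33 °C; NH3 evaporated; cold brine; product (bp about 23 °C) distilled into a cold trap, dried, kept as a cold THF solution
Reagents that add atoms: none
Why: The threefold action of NaNH2 (loss of MeOH, loss of HCl, deprotonation) is the classical preparation of alkoxyacetylenes from chloroacetaldehyde acetals, and distilling the alkyne leaves behind the methoxide and ammonia that would otherwise consume the benzylic bromide of the next step.

Step 6
Reactants: 12 methoxyacetylene; 13 4-(benzyloxy)benzyl bromide
Product: 15 1-(benzyloxy)-4-(3-methoxyprop-2-yn-1-yl)benzene, via lithium methoxyacetylide 14 (not isolated)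
Conditions: 12 (1.2 equiv), n-BuLi (1.1 equiv), THF, −78 °C; then 13, DMPU, −78 °C to rt; neutral work-up, chromatography on Et3N-washed silica
Reagents that add atoms: none
Why: SN2 alkylation of a lithium alkoxyacetylide in THF with a dipolar cosolvent is the standard entry to 1-alkoxyalk-1-ynes, and a p-alkoxybenzyl bromide is among the most reactive electrophiles for it, so the reaction can be run cold and without excess base.

Step 7
Reactants: 9 3-[2-(3-methoxyphenyl)ethyl]cyclobut-2-en-1-one; 15 1-(benzyloxy)-4-(3-methoxyprop-2-yn-1-yl)benzene
Product: 20 2-[4-(benzyloxy)benzyl]-3-methoxy-5-[2-(3-methoxyphenyl)ethyl]phenol, via vinylketene 16 (not isolated), via 4-alkenylcyclobutenone 17 (not isolated), via dienylketene 18 (not isolated), via cyclohexa-2,4-dienone 19 (not isolated)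
Conditions: 15 (1.3 equiv), toluene (about 1 M), sealed tube, argon, 80 °C, then 140 °C
Reagents that add atoms: none
Why: This is the Danheiser benzannulation, a known cascade of four pericyclic events between a cyclobutenone and an alkynyl ether. At 80 °C the four-electron electrocyclic opening of 9 (cleavage of the C(=O)–CH2 bond) gives vinylketene 16, whose ketene unit adds ynol ether 15 in a (2+2) cycloaddition to give 4-alkenylcyclobutenone 17 and so makes bonds C1–C2 and C3–C4 of ring B. At 140 °C 17 opens reversibly at the bond between its carbonyl carbon and its sp3 carbon to dienylketene 18, and the isomer with the alkenyl group turned towards the ketene closes ring B by a six-electron disrotatory electrocyclization (bond C1–C6, ketene carbon to terminal CH2) to cyclohexa-2,4-dienone 19, which tautomerizes irreversibly to phenol 20. The one selectivity required is the orientation of the (2+2) step, and the substrate secures it: donation from the methoxy oxygen makes the benzyl-bearing alkyne carbon the nucleophilic one, it bonds to the electrophilic ketene carbonyl carbon, and the benzyl group therefore has to end up at C2 between OH and OMe. Because 9 is substituted only at its C3, positions C4 and C6 of ring B emerge as CH and the chain sits at C5, and no stereocentre survives, since the single one in 17 is erased on ring opening. An O-methyl group offers no β-hydrogen for retro-ene loss of an alkene, so 15 should tolerate the temperature, the three aryl ethers are inert to neutral thermolysis, and every atom of both partners is retained in 20.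

Step 8
Reactants: 20 2-[4-(benzyloxy)benzyl]-3-methoxy-5-[2-(3-methoxyphenyl)ethyl]phenol
Product: 21 2-(4-hydroxybenzyl)-3-methoxy-5-[2-(3-methoxyphenyl)ethyl]phenol (IN0509)
Conditions: H2 (1 atm), Pd/C, EtOAc–EtOH, rt
Reagents that add atoms: none
Why: Catalytic hydrogenolysis of a benzyl aryl ether cleaves only the O–CH2Ph bond, while the diarylmethane and bibenzyl C–C bonds, the methyl ethers and the arenes are inert at this pressure and temperature.

Compound list
1 | 1-(trimethylsilyl)propyne | CC#C[Si](C)(C)C | starting material
2 | 3-methoxybenzyl bromide | COc1cccc(CBr)c1 | starting material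
3 | 3-lithio-1-(trimethylsilyl)propyne | [Li]CC#C[Si](C)(C)C | intermediate
4 | [4-(3-methoxyphenyl)but-1-yn-1-yl]trimethylsilane | COc1cccc(CCC#C[Si](C)(C)C)c1 | intermediate
5 | 1-(but-3-yn-1-yl)-3-methoxybenzene | C#CCCc1cccc(OC)c1 | intermediate
6 | trichloroacetyl chloride | O=C(Cl)C(Cl)(Cl)Cl | starting material
7 | dichloroketene | O=C=C(Cl)Cl | intermediate
8 | 4,4-dichloro-3-[2-(3-methoxyphenyl)ethyl]cyclobut-2-en-1-one | O=C1C=C(CCc2cccc(OC)c2)C1(Cl)Cl | intermediate
9 | 3-[2-(3-methoxyphenyl)ethyl]cyclobut-2-en-1-one | O=C1C=C(CCc2cccc(OC)c2)C1 | intermediate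
10 | chloroacetaldehyde dimethyl acetal (2-chloro-1,1-dimethoxyethane) | COC(CCl)OC | starting material
11 | sodium methoxyacetylide | [Na]C#COC | intermediate
12 | methoxyacetylene | C#COC | intermediate
13 | 4-(benzyloxy)benzyl bromide | BrCc1ccc(OCc2ccccc2)cc1 | starting material
14 | lithium methoxyacetylide | [Li]C#COC | intermediate
15 | 1-(benzyloxy)-4-(3-methoxyprop-2-yn-1-yl)benzene | COC#CCc1ccc(OCc2ccccc2)cc1 | intermediate
16 | 5-(3-methoxyphenyl)-3-methylidenepent-1-en-1-one (vinylketene) | O=C=CC(=C)CCc1cccc(OC)c1 | intermediate
17 | 2-[4-(benzyloxy)benzyl]-3-methoxy-4-[4-(3-methoxyphenyl)but-1-en-2-yl]cyclobut-2-en-1-one (racemic, transient) | O=C1C(Cc2ccc(OCc3ccccc3)cc2)=C(OC)C1C(=C)CCc1cccc(OC)c1 | intermediate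
18 | (3E)-2-[4-(benzyloxy)benzyl]-3-methoxy-7-(3-methoxyphenyl)-5-methylidenehepta-1,3-dien-1-one (dienylketene, ketene carbon and alkenyl group cis) | O=C=C(Cc1ccc(OCc2ccccc2)cc1)/C(OC)=C\C(=C)CCc1cccc(OC)c1 | intermediate
19 | 2-[4-(benzyloxy)benzyl]-3-methoxy-5-[2-(3-methoxyphenyl)ethyl]cyclohexa-2,4-dien-1-one | O=C1CC(CCc2cccc(OC)c2)=CC(OC)=C1Cc1ccc(OCc2ccccc2)cc1 | intermediate
20 | 2-[4-(benzyloxy)benzyl]-3-methoxy-5-[2-(3-methoxyphenyl)ethyl]phenol | COc1cccc(CCc2cc(O)c(Cc3ccc(OCc4ccccc4)cc3)c(OC)c2)c1 | intermediate
21 | 2-(4-hydroxybenzyl)-3-methoxy-5-[2-(3-methoxyphenyl)ethyl]phenol (IN0509) | COc1cccc(CCc2cc(O)c(Cc3ccc(O)cc3)c(OC)c2)c1 | target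

Total step count: 8. Longest linear sequence: 6 steps (1, 2, 3, 4, 7, 8). Steps 5 and 6 form a parallel branch.

Steps most likely to fail

Step 6. Three things may go wrong:
- The alkoxyacetylide is a sluggish nucleophile.
- The CH2 group of the product is both benzylic and propargylic, so base-induced migration of the triple bond can set in.
- The ynol ether can be hydrated on acidic supports during isolation.

The fallback changes the oxygen substituent of the alkyne from methyl to silyl and installs the methyl group after ring B exists. This is possible because ring B is symmetric about its C2–C5 axis apart from the OH/OMe difference.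

The fallback sets out from bromide 13. CuBr-catalysed coupling with ethynylmagnesium bromide in THF should give 1-(benzyloxy)-4-(prop-2-yn-1-yl)benzene F1. Deprotonation with LiN(SiMe3)2 and oxidation of the acetylide with lithium tert-butyl peroxide should give lithium 3-[4-(benzyloxy)phenyl]prop-1-yn-1-olate F2. This is O-silylated in the same flask with i-Pr3SiOTf to ({3-[4-(benzyloxy)phenyl]prop-1-yn-1-yl}oxy)triisopropylsilane F3.

Siloxyalkynes are established partners in this benzannulation. Heating F3 with cyclobutenone 9 as in step 7 should give 2-[4-(benzyloxy)benzyl]-5-[2-(3-methoxyphenyl)ethyl]-3-(triisopropylsilyloxy)phenol F4. MeI and K2CO3 in acetone methylate the free phenol to {2-[4-(benzyloxy)benzyl]-3-methoxy-5-[2-(3-methoxyphenyl)ethyl]phenoxy}triisopropylsilane F5. Bu4NF in THF removes the silyl group, and the fallback rejoins the route at 20. Steps 5 and 6, and with them the volatile methoxyacetylene, are then no longer needed.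

Step 7. Four things may go wrong:
- The phenol already formed can capture the vinylketene by O-acylation. Brief treatment of the crude product with methanolic KOH would reverse this, and the benzyl ether tolerates it.
- The ketene can dimerise at the concentration needed.
- The cascade can stall at the four-membered adduct.
- The ynol ether can decay slowly during long heating.

The fallback generates the same vinylketene at room temperature by a photochemical Wolff rearrangement, so the cyclobutenone and the first heating period are not needed.

It sets out from alkyne 5. Markovnikov addition of HI (made from NaI, Me3SiCl and water in MeCN) should give 1-(3-iodobut-3-en-1-yl)-3-methoxybenzene F6. Iodine–lithium exchange with t-BuLi gives [4-(3-methoxyphenyl)but-1-en-2-yl]lithium F7. Acylation with N-methoxy-N-methylacetamide (Weinreb ketone synthesis) gives 5-(3-methoxyphenyl)-3-methylidenepentan-2-one F8.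

Detrifluoroacetylative diazo transfer follows. LiN(SiMe3)2 and CF3CO2CH2CF3 give 1,1,1-trifluoro-7-(3-methoxyphenyl)-5-methylideneheptane-2,4-dione F9. MsN3, Et3N and water in MeCN then give 1-diazo-5-(3-methoxyphenyl)-3-methylidenepentan-2-one F10.

Irradiation of F10 through Pyrex, which spares the aryl ethers, in the presence of ynol ether 15 expels nitrogen and gives vinylketene 16. This is trapped as 17, and a short period in refluxing toluene completes the cascade. The fallback rejoins the route at 20.

Step 3. Dichloroketene may polymerise faster than it adds to an unactivated terminal alkyne. ZnCl2 may degrade the product, and chloride migration may occur in the adduct.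

The fallback replaces the ketene by a keteniminium salt and needs no dechlorination. It sets out from alkyne 5. N,N-dimethylacetamide, Tf2O and 2,4,6-collidine in refluxing ClCH2CH2Cl generate N,N-dimethylketeniminium triflate F11. Its (2+2) cycloaddition to 5, with the same regiochemical sense, gives N-{3-[2-(3-methoxyphenyl)ethyl]cyclobut-2-en-1-ylidene}-N-methylmethanaminium triflate F12. Aqueous hydrolysis of the iminium salt gives the ketone, and the fallback rejoins the route at 9, so step 4 is bypassed as well.

Further compounds
F1 | step 6 | 1-(benzyloxy)-4-(prop-2-yn-1-yl)benzene | C#CCc1ccc(OCc2ccccc2)cc1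
F2 | step 6 | lithium 3-[4-(benzyloxy)phenyl]prop-1-yn-1-olate | [Li+].[O-]C#CCc1ccc(OCc2ccccc2)cc1
F3 | step 6 | ({3-[4-(benzyloxy)phenyl]prop-1-yn-1-yl}oxy)triisopropylsilane | CC(C)[Si](OC#CCc1ccc(OCc2ccccc2)cc1)(C(C)C)C(C)C
F4 | step 6 | 2-[4-(benzyloxy)benzyl]-5-[2-(3-methoxyphenyl)ethyl]-3-(triisopropylsilyloxy)phenol | COc1cccc(CCc2cc(O)c(Cc3ccc(OCc4ccccc4)cc3)c(O[Si](C(C)C)(C(C)C)C(C)C)c2)c1
F5 | step 6 | {2-[4-(benzyloxy)benzyl]-3-methoxy-5-[2-(3-methoxyphenyl)ethyl]phenoxy}triisopropylsilane | COc1cccc(CCc2cc(OC)c(Cc3ccc(OCc4ccccc4)cc3)c(O[Si](C(C)C)(C(C)C)C(C)C)c2)c1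
F6 | step 7 | 1-(3-iodobut-3-en-1-yl)-3-methoxybenzene | C=C(I)CCc1cccc(OC)c1
F7 | step 7 | [4-(3-methoxyphenyl)but-1-en-2-yl]lithium | [Li]C(=C)CCc1cccc(OC)c1
F8 | step 7 | 5-(3-methoxyphenyl)-3-methylidenepentan-2-one | CC(=O)C(=C)CCc1cccc(OC)c1
F9 | step 7 | 1,1,1-trifluoro-7-(3-methoxyphenyl)-5-methylideneheptane-2,4-dione | FC(F)(F)C(=O)CC(=O)C(=C)CCc1cccc(OC)c1
F10 | step 7 | 1-diazo-5-(3-methoxyphenyl)-3-methylidenepentan-2-one | [N-]=[N+]=CC(=O)C(=C)CCc1cccc(OC)c1
F11 | step 3 | N,N-dimethylketeniminium triflate | C=C=[N+](C)C.[O-]S(=O)(=O)C(F)(F)F
F12 | step 3 | N-{3-[2-(3-methoxyphenyl)ethyl]cyclobut-2-en-1-ylidene}-N-methylmethanaminium triflate | C[N+](C)=C1C=C(CCc2cccc(OC)c2)C1.[O-]S(=O)(=O)C(F)(F)F
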